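**Plan**

- Ring A (the benzoic acid ring) carries the aryloxy group on C6 and the carboxyl group on C1 as neighbours, and C1 is flanked on its other side by the C2 methoxy group. A 3-methoxyaryne leaves exactly this pattern after it takes up an oxygen nucleophile at its far carbon and an electrophile at its near carbon.
- After removal of three silyl ethers and one benzyl ether, the retrosynthesis cuts the diaryl ether bond O–C6 and the C1–CO2H bond in one operation. This leads back to a ring A ortho-silylaryl triflate, the ring B phenol and CO2.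
- Ring A fragment: the C1–Si bond is cut by directed ortho-metalation, the tertiary C–OH bond by alkene hydration, and the carbinol C–CH2 bond by methallylation of 4-hydroxy-2-methoxybenzaldehyde. Ring B fragment: the O-benzyl bond and the formyl C–C bond ortho to the phenol of 2-methoxy-4-methylphenol.
- Forward: no ring is formed, both benzene rings are bought. Side chain (steps 1–5), aryne precursor (steps 6–7), ring B phenol (steps 8–12), union with CO2 (step 13), unmasking (steps 14–15).
- The only stereocentre, the (S)-benzylic carbinol, comes from a Brown methallylboration with the borane of the (+)-α-pinene series, made from (−)-Ipc2BOMe. It is carried on as a silyl ether.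

Key step: step 13

Remark on numbering: ring A is numbered as in the target acid (C1 carboxyl, C2 methoxy, C3 side chain, C6 aryloxy); ring B is the phenoxy ring.
Remark on reagents: (−)-Ipc2BOMe and 2-methylallylmagnesium chloride (THF solution) are taken as purchased reagents.

**Route**

Step 1
Reactants: 1 4-hydroxy-2-methoxybenzaldehyde
Product: 2 4-formyl-3-methoxyphenyl N-isopropylcarbamate
Conditions: iPrNCO (1.2 equiv), Et3N (0.1 equiv), CH2Cl2, rt
Reagents that add atoms: isopropyl isocyanate, CC(C)N=C=O
Why: Amine-catalysed addition of the phenol to the isocyanate (carbamoylation) should give the N-monoalkyl O-aryl carbamate, which later directs the ortho-metalation and is cleavable under mild base, while the aldehyde is untouched.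

Step 2
Reactants: 2 4-formyl-3-methoxyphenyl N-isopropylcarbamate
Product: 4 (S)-4-(1-hydroxy-3-methylbut-3-en-1-yl)-3-methoxyphenyl N-isopropylcarbamate, via borinic ester 3 (not isolated)
Conditions: (−)-Ipc2BOMe (1.5 equiv), 2-methylallylmagnesium chloride (1.4 equiv), Et2O, 0 °C → rt; then 2, −78 °C; then pH 7 phosphate buffer, MeOH, 30% H2O2, 0 °C → rt
Reagents that add atoms: 2-methylallylmagnesium chloride, C=C(C)C[Mg]Cl (its methallyl group is passed on by B-(2-methylallyl)diisopinocampheylborane, C=C(C)CB([C@@H]1C[C@@H]2C[C@H]([C@H]1C)C2(C)C)[C@@H]1C[C@@H]2C[C@H]([C@H]1C)C2(C)C, formed in the flask from it and (−)-Ipc2BOMe)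
Why: Brown asymmetric methallylboration through a closed chair transition state, in which the isopinocampheyl groups of the (+)-α-pinene series direct the methallyl group to the Si face of the aryl aldehyde (the sense established for benzaldehyde) and so set the (S)-carbinol, while the slight deficit of Grignard reagent and the buffered oxidative work-up spare the base-labile N–H carbamate.

Step 3
Reactants: 4 (S)-4-(1-hydroxy-3-methylbut-3-en-1-yl)-3-methoxyphenyl N-isopropylcarbamate
Product: 5 (S)-4-(1,3-dihydroxy-3-methylbutyl)-3-methoxyphenyl N-isopropylcarbamate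
Conditions: Co(acac)2 (20 mol%), PhSiH3, O2 (1 atm), THF, rt
Reagents that add atoms: dioxygen, O=O
Why: Mukaiyama hydration (cobalt-mediated hydrogen-atom transfer to the 1,1-disubstituted alkene, trapping of the tertiary radical by O2 and reduction of the peroxide by the silane) should give the Markovnikov tertiary alcohol under neutral conditions that leave the carbinol stereocentre and the carbamate alone.

Step 4
Reactants: 5 (S)-4-(1,3-dihydroxy-3-methylbutyl)-3-methoxyphenyl N-isopropylcarbamate
Product: 6 (S)-4-[1-(tert-butyldimethylsilyloxy)-3-hydroxy-3-methylbutyl]-3-methoxyphenyl N-isopropylcarbamate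
Conditions: TBSCl, imidazole, DMF, rt
Reagents that add atoms: tert-butyldimethylsilyl chloride, CC(C)(C)[Si](C)(C)Cl
Why: Corey silylation with a silyl chloride and imidazole reacts with the secondary alcohol but not with the tertiary alcohol or the carbamate N–H, so the benzylic carbinol is masked selectively.

Step 5
Reactants: 6 (S)-4-[1-(tert-butyldimethylsilyloxy)-3-hydroxy-3-methylbutyl]-3-methoxyphenyl N-isopropylcarbamate
Product: 7 (S)-4-[1-(tert-butyldimethylsilyloxy)-3-methyl-3-(triethylsilyloxy)butyl]-3-methoxyphenyl N-isopropylcarbamate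
Conditions: TESOTf, 2,6-lutidine, CH2Cl2, −78 → 0 °C
Reagents that add atoms: triethylsilyl trifluoromethanesulfonate, CC[Si](CC)(CC)OS(=O)(=O)C(F)(F)F
Why: Silylation with a silyl triflate and a hindered pyridine base is the standard way to cap a tertiary alcohol, which removes the last O–H proton that could quench organolithium or aryl anion intermediates later.

Step 6
Reactants: 7 (S)-4-[1-(tert-butyldimethylsilyloxy)-3-methyl-3-(triethylsilyloxy)butyl]-3-methoxyphenyl N-isopropylcarbamate
Product: 11 (S)-4-[1-(tert-butyldimethylsilyloxy)-3-methyl-3-(triethylsilyloxy)butyl]-3-methoxy-2-(trimethylsilyl)phenyl N-isopropylcarbamate, via N-silyl carbamate 8 (not isolated), via aryllithium 9 (not isolated), via N-silyl arylsilane 10 (not isolated)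
Conditions: TMSOTf, TMEDA, Et2O, 0 °C → rt; n-BuLi, TMEDA, −78 °C; TMSCl, −78 °C → rt; aq. NH4Cl
Reagents that add atoms: chlorotrimethylsilane, C[Si](C)(C)Cl
Why: Directed ortho-metalation in the Hoppe variant, in which the N–H carbamate is first silylated on nitrogen in the flask so that it behaves as a tertiary carbamate, should place lithium on the ring carbon flanked by both the carbamate and the methoxy oxygen (cooperative direction), where TMSCl then forms the C–Si bond and the N–Si bond falls off on aqueous work-up.

Step 7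
Reactants: 11 (S)-4-[1-(tert-butyldimethylsilyloxy)-3-methyl-3-(triethylsilyloxy)butyl]-3-methoxy-2-(trimethylsilyl)phenyl N-isopropylcarbamate
Product: 13 (S)-4-[1-(tert-butyldimethylsilyloxy)-3-methyl-3-(triethylsilyloxy)butyl]-3-methoxy-2-(trimethylsilyl)phenyl trifluoromethanesulfonate, via ortho-silyl phenol 12 (not isolated)
Conditions: DBU, Et2NH, MeCN, 40 °C; then PhNTf2, rt
Reagents that add atoms: N-phenylbis(trifluoromethanesulfonimide), O=S(=O)(N(c1ccccc1)S(=O)(=O)C(F)(F)F)C(F)(F)F
Why: DBU-induced E1cB fragmentation of the N-monoalkyl carbamate releases the phenoxide and isopropyl isocyanate (scavenged by diethylamine as a urea), and the phenoxide is triflated in the same flask by PhNTf2, the established one-pot passage from ortho-silylaryl carbamates to ortho-silylaryl triflates that leaves the C–Si bond and the silyl ethers alone.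

Step 8
Reactants: 14 2-methoxy-4-methylphenol
Product: 15 2-hydroxy-3-methoxy-5-methylbenzaldehyde
Conditions: MgCl2, Et3N, (CH2O)n, MeCN, reflux; 1 M HCl work-up
Reagents that add atoms: formaldehyde (as paraformaldehyde), C=O
Why: Magnesium-mediated ortho-formylation (Casnati–Skattebøl reaction), in which the magnesium phenoxide delivers formaldehyde to the only free ortho position and a second formaldehyde oxidises the hydroxymethyl intermediate by hydride transfer.

Step 9
Reactants: 15 2-hydroxy-3-methoxy-5-methylbenzaldehyde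
Product: 16 2,3-dihydroxy-5-methylbenzaldehyde
Conditions: BBr3, CH2Cl2, −78 → 0 °C; H2O
Reagents that add atoms: none
Why: Lewis acid cleavage of the aryl methyl ether by BBr3, assisted by chelation to the neighbouring phenol, should free the catechol at a stage where no other methyl ether is present.

Step 10
Reactants: 16 2,3-dihydroxy-5-methylbenzaldehyde
Product: 19 3-(benzyloxy)-2-hydroxy-5-methylbenzaldehyde, via disodium catecholate 17 (not isolated), via sodium phenoxide 18 (not isolated)
Conditions: NaH (2.2 equiv), DMSO, rt; BnBr (1.0 equiv), rt; 1 M HCl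
Reagents that add atoms: benzyl bromide, BrCc1ccccc1
Why: Williamson etherification of the dianion, in which the 2-phenoxide is delocalised into the formyl group and held in a sodium chelate so that the 3-phenoxide is alkylated, the known selectivity of 2,3-dihydroxybenzaldehydes.

Step 11
Reactants: 19 3-(benzyloxy)-2-hydroxy-5-methylbenzaldehyde
Product: 20 2-(benzyloxy)-6-(hydroxymethyl)-4-methylphenol
Conditions: NaBH4, THF/MeOH, 0 °C
Reagents that add atoms: none
Why: Borohydride reduction of the aldehyde removes the carbonyl group that would otherwise intercept the aryl anion of the key step.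

Step 12
Reactants: 20 2-(benzyloxy)-6-(hydroxymethyl)-4-methylphenol
Product: 21 2-(benzyloxy)-4-methyl-6-[(triisopropylsilyloxy)methyl]phenol
Conditions: TIPSCl, imidazole, CH2Cl2, 0 °C → rt
Reagents that add atoms: triisopropylsilyl chloride, CC(C)[Si](Cl)(C(C)C)C(C)C
Why: Silylation with a bulky silyl chloride and imidazole takes the primary benzylic hydroxyl in preference to the doubly flanked, hydrogen-bonded phenol, as is known for salicyl alcohols.

Step 13
Reactants: 13 (S)-4-[1-(tert-butyldimethylsilyloxy)-3-methyl-3-(triethylsilyloxy)butyl]-3-methoxy-2-(trimethylsilyl)phenyl trifluoromethanesulfonate; 21 2-(benzyloxy)-4-methyl-6-[(triisopropylsilyloxy)methyl]phenol (1.5 equiv); 22 carbon dioxide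
Product: 27 (S)-6-[2-(benzyloxy)-4-methyl-6-(triisopropylsilyloxymethyl)phenoxy]-3-[1-(tert-butyldimethylsilyloxy)-3-methyl-3-(triethylsilyloxy)butyl]-2-methoxybenzoic acid, via potassium phenoxide 23 (not isolated), via aryne 24 (not isolated), via aryl potassium adduct 25 (not isolated), via potassium carboxylate 26 (not isolated)
Conditions: 21, KH (1.5 equiv), THF, 0 °C; 18-crown-6, KF, CO2 (1 atm), 0 °C; 13 in THF added over 2 h, 0 °C → rt; 10% aq. citric acid
Reagents that add atoms: none
Why: Proposed new method: fluoride from KF/18-crown-6 attacks the trimethylsilyl group of 13 and triflate leaves, giving aryne 24 with its triple bond between C1 and C6; phenoxide 23 adds through oxygen to C6, and the aryl anion 25 left at C1, stabilised inductively by the C2 methoxy and C6 aryloxy oxygens, is carboxylated by dissolved CO2 to carboxylate 26, which is protonated on work-up. The closest known reaction types are the O-arylation of phenols by arynes released from ortho-silylaryl triflates and the three-component couplings in which such an aryne takes up an imine, an aminosilane or chloride and then CO2 under KF/18-crown-6; a phenoxide as the first partner has not been shown. No ring is closed and no stereocentre is formed, so the (S)-carbinol only rides along as its silyl ether. The regiochemistry needed (oxygen at C6, carbon at C1) is secured by the C2 methoxy group, whose σ-withdrawal distorts the aryne so that nucleophiles attack the distal carbon and place the charge next to oxygen. Carboxylation must outrun protonation and cyclisation, which substrate and medium secure: the phenoxide is made with KH so that no conjugate acid remains, ring B carries no carbonyl group that could lead to a xanthone, and every ortho and para position of the phenoxide is substituted so that only O-arylation is open. Slow addition of 13 keeps the aryne dilute against an excess of 23, which limits capture of the aryne by the product carboxylate.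

Step 14
Reactants: 27 (S)-6-[2-(benzyloxy)-4-methyl-6-(triisopropylsilyloxymethyl)phenoxy]-3-[1-(tert-butyldimethylsilyloxy)-3-methyl-3-(triethylsilyloxy)butyl]-2-methoxybenzoic acid
Product: 28 (S)-3-[1-(tert-butyldimethylsilyloxy)-3-methyl-3-(triethylsilyloxy)butyl]-6-[2-hydroxy-4-methyl-6-(triisopropylsilyloxymethyl)phenoxy]-2-methoxybenzoic acid
Conditions: H2 (1 atm), 10% Pd/C, EtOAc, rt
Reagents that add atoms: none
Why: Hydrogenolysis of the aryl benzyl ether over Pd/C is done while the secondary and primary benzylic C–O bonds are still silylated, so that in neutral ethyl acetate neither they nor the diaryl ether should be reduced.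

Step 15
Reactants: 28 (S)-3-[1-(tert-butyldimethylsilyloxy)-3-methyl-3-(triethylsilyloxy)butyl]-6-[2-hydroxy-4-methyl-6-(triisopropylsilyloxymethyl)phenoxy]-2-methoxybenzoic acid
Product: 29 3-[(1S)-1,3-dihydroxy-3-methylbutyl]-6-[2-hydroxy-6-(hydroxymethyl)-4-methylphenoxy]-2-methoxybenzoic acid (CNP0452050.2)
Conditions: TBAF, AcOH (1:1, 10 equiv), THF, rt → 45 °C
Reagents that add atoms: none
Why: Fluoride-induced cleavage of the three silyl ethers (driven by Si–F bond formation), buffered with acetic acid so that the electron-rich benzylic carbinol meets neither strong acid nor strong base and the stereocentre is not touched.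

**Compound list**

1 | 4-hydroxy-2-methoxybenzaldehyde | COc1cc(O)ccc1C=O | starting material
2 | 4-formyl-3-methoxyphenyl N-isopropylcarbamate | COc1cc(OC(=O)NC(C)C)ccc1C=O | intermediate
3 | O-diisopinocampheylboryl derivative (borinic ester) of 4 | COc1cc(OC(=O)NC(C)C)ccc1[C@@H](OB([C@@H]2C[C@@H]3C[C@H]([C@H]2C)C3(C)C)[C@@H]2C[C@@H]3C[C@H]([C@H]2C)C3(C)C)CC(C)=C | intermediate (not isolated)
4 | (S)-4-(1-hydroxy-3-methylbut-3-en-1-yl)-3-methoxyphenyl N-isopropylcarbamate | COc1cc(OC(=O)NC(C)C)ccc1[C@@H](O)CC(C)=C | intermediate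
5 | (S)-4-(1,3-dihydroxy-3-methylbutyl)-3-methoxyphenyl N-isopropylcarbamate | COc1cc(OC(=O)NC(C)C)ccc1[C@@H](O)CC(C)(C)O | intermediate
6 | (S)-4-[1-(tert-butyldimethylsilyloxy)-3-hydroxy-3-methylbutyl]-3-methoxyphenyl N-isopropylcarbamate | COc1cc(OC(=O)NC(C)C)ccc1[C@@H](O[Si](C)(C)C(C)(C)C)CC(C)(C)O | intermediate
7 | (S)-4-[1-(tert-butyldimethylsilyloxy)-3-methyl-3-(triethylsilyloxy)butyl]-3-methoxyphenyl N-isopropylcarbamate | COc1cc(OC(=O)NC(C)C)ccc1[C@@H](O[Si](C)(C)C(C)(C)C)CC(C)(C)O[Si](CC)(CC)CC | intermediate
8 | N-trimethylsilyl derivative of 7 | COc1cc(OC(=O)N(C(C)C)[Si](C)(C)C)ccc1[C@@H](O[Si](C)(C)C(C)(C)C)CC(C)(C)O[Si](CC)(CC)CC | intermediate (not isolated)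
9 | aryllithium from 8, lithium on the ring carbon between carbamate and methoxy | COc1c([Li])c(OC(=O)N(C(C)C)[Si](C)(C)C)ccc1[C@@H](O[Si](C)(C)C(C)(C)C)CC(C)(C)O[Si](CC)(CC)CC | intermediate (not isolated)
10 | N-trimethylsilyl derivative of 11 | COc1c([Si](C)(C)C)c(OC(=O)N(C(C)C)[Si](C)(C)C)ccc1[C@@H](O[Si](C)(C)C(C)(C)C)CC(C)(C)O[Si](CC)(CC)CC | intermediate (not isolated)
11 | (S)-4-[1-(tert-butyldimethylsilyloxy)-3-methyl-3-(triethylsilyloxy)butyl]-3-methoxy-2-(trimethylsilyl)phenyl N-isopropylcarbamate | COc1c([Si](C)(C)C)c(OC(=O)NC(C)C)ccc1[C@@H](O[Si](C)(C)C(C)(C)C)CC(C)(C)O[Si](CC)(CC)CC | intermediate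
12 | (S)-4-[1-(tert-butyldimethylsilyloxy)-3-methyl-3-(triethylsilyloxy)butyl]-3-methoxy-2-(trimethylsilyl)phenol (present as its DBU salt) | COc1c([Si](C)(C)C)c(O)ccc1[C@@H](O[Si](C)(C)C(C)(C)C)CC(C)(C)O[Si](CC)(CC)CC | intermediate (not isolated)
13 | (S)-4-[1-(tert-butyldimethylsilyloxy)-3-methyl-3-(triethylsilyloxy)butyl]-3-methoxy-2-(trimethylsilyl)phenyl trifluoromethanesulfonate | COc1c([Si](C)(C)C)c(OS(=O)(=O)C(F)(F)F)ccc1[C@@H](O[Si](C)(C)C(C)(C)C)CC(C)(C)O[Si](CC)(CC)CC | intermediate
14 | 2-methoxy-4-methylphenol | COc1cc(C)ccc1O | starting material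
15 | 2-hydroxy-3-methoxy-5-methylbenzaldehyde | COc1cc(C)cc(C=O)c1O | intermediate
16 | 2,3-dihydroxy-5-methylbenzaldehyde | Cc1cc(O)c(O)c(C=O)c1 | intermediate
17 | disodium salt of 16 | Cc1cc([O-])c([O-])c(C=O)c1.[Na+].[Na+] | intermediate (not isolated)
18 | sodium salt of 19 | Cc1cc(OCc2ccccc2)c([O-])c(C=O)c1.[Na+] | intermediate (not isolated)
19 | 3-(benzyloxy)-2-hydroxy-5-methylbenzaldehyde | Cc1cc(OCc2ccccc2)c(O)c(C=O)c1 | intermediate
20 | 2-(benzyloxy)-6-(hydroxymethyl)-4-methylphenol | Cc1cc(CO)c(O)c(OCc2ccccc2)c1 | intermediate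
21 | 2-(benzyloxy)-4-methyl-6-[(triisopropylsilyloxy)methyl]phenol | Cc1cc(CO[Si](C(C)C)(C(C)C)C(C)C)c(O)c(OCc2ccccc2)c1 | intermediate
22 | carbon dioxide | O=C=O | starting material
23 | potassium salt of 21 | Cc1cc(CO[Si](C(C)C)(C(C)C)C(C)C)c([O-])c(OCc2ccccc2)c1.[K+] | intermediate (not isolated)
24 | (S)-4-[1-(tert-butyldimethylsilyloxy)-3-methyl-3-(triethylsilyloxy)butyl]-3-methoxybenzyne (triple bond between the former C–Si and C–OTf carbons) | COC1=C([C@@H](O[Si](C)(C)C(C)(C)C)CC(C)(C)O[Si](CC)(CC)CC)C=CC#C1 | intermediate (not isolated)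
25 | aryl potassium adduct, potassium on ring A C1 between the methoxy and aryloxy groups | COc1c([K])c(Oc2c(OCc3ccccc3)cc(C)cc2CO[Si](C(C)C)(C(C)C)C(C)C)ccc1[C@@H](O[Si](C)(C)C(C)(C)C)CC(C)(C)O[Si](CC)(CC)CC | intermediate (not isolated)
26 | potassium salt of 27 | COc1c(C(=O)[O-])c(Oc2c(OCc3ccccc3)cc(C)cc2CO[Si](C(C)C)(C(C)C)C(C)C)ccc1[C@@H](O[Si](C)(C)C(C)(C)C)CC(C)(C)O[Si](CC)(CC)CC.[K+] | intermediate (not isolated)
27 | (S)-6-[2-(benzyloxy)-4-methyl-6-(triisopropylsilyloxymethyl)phenoxy]-3-[1-(tert-butyldimethylsilyloxy)-3-methyl-3-(triethylsilyloxy)butyl]-2-methoxybenzoic acid | COc1c(C(=O)O)c(Oc2c(OCc3ccccc3)cc(C)cc2CO[Si](C(C)C)(C(C)C)C(C)C)ccc1[C@@H](O[Si](C)(C)C(C)(C)C)CC(C)(C)O[Si](CC)(CC)CC | intermediate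
28 | (S)-3-[1-(tert-butyldimethylsilyloxy)-3-methyl-3-(triethylsilyloxy)butyl]-6-[2-hydroxy-4-methyl-6-(triisopropylsilyloxymethyl)phenoxy]-2-methoxybenzoic acid | COc1c(C(=O)O)c(Oc2c(O)cc(C)cc2CO[Si](C(C)C)(C(C)C)C(C)C)ccc1[C@@H](O[Si](C)(C)C(C)(C)C)CC(C)(C)O[Si](CC)(CC)CC | intermediate
29 | 3-[(1S)-1,3-dihydroxy-3-methylbutyl]-6-[2-hydroxy-6-(hydroxymethyl)-4-methylphenoxy]-2-methoxybenzoic acid | COc1c([C@@H](O)CC(C)(C)O)ccc(Oc2c(O)cc(C)cc2CO)c1C(=O)O | target

**Step count and risks**

Total: 15 steps. Longest linear sequence: 10 steps (steps 1–7, then 13–15); the ring B branch (steps 8–12) has 5 steps.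

Steps most likely to fail:

1. Step 13 (the new coupling). The phenoxide may be bound by CO2 as an aryl carbonate and then add too slowly. The aryl anion may be protonated before it meets CO2. The product carboxylate may itself be arylated, and the triethylsilyl ether may be slowly lost under fluoride. The fallback uses known chemistry and sets out from 13 and 21. CsF in MeCN at rt without CO2 (aryne O-arylation of a phenol, the aryl anion taking the phenol proton) should give the decarboxy diaryl ether F1. n-BuLi/TMEDA in THF at −20 °C should then metalate ring A at C1, the position between the methoxy and aryloxy oxygens (directed ortho-metalation), to give aryllithium F2. CO2 gas should convert it into lithium carboxylate F3, and citric acid work-up returns the route at 27.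

2. Step 6 (ortho-silylation). Metalation may take place at the other ortho position of the carbamate (C5) or stay incomplete beside the crowded methoxy group, and the transiently N-silylated carbamate may collapse under n-BuLi. The fallback sets out from 7 and changes the directing group. DBU/Et2NH (MeCN, 40 °C) should free phenol F4. ClCONEt2/K2CO3 (MeCN, reflux) should give N,N-diethylcarbamate F5, the strongest oxygen-based directing group, which needs no nitrogen protection. s-BuLi/TMEDA (THF, −78 °C) should give aryllithium F6, and TMSCl should give arylsilane F7. Cp2Zr(H)Cl (THF, rt) should cleave the tertiary carbamate reductively to phenol 12, where the route is rejoined; 12 is triflated with PhNTf2/Et3N to 13.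

3. Step 2 (methallylboration). Enantioselectivity may erode with the ortho-methoxy aldehyde, and the base-labile carbamate may be lost during oxidation of the borinate. The fallback sets out from 2 and sets the stereocentre by ketone reduction instead. Zinc-mediated Barbier methallylation (Zn, 3-bromo-2-methylpropene, THF/sat. aq. NH4Cl) should give racemic homoallylic alcohol F8. Mukaiyama hydration as in step 3 should give racemic diol F9. MnO2 (CH2Cl2) should oxidise only the benzylic alcohol to β-hydroxy ketone F10. Noyori transfer hydrogenation with RuCl[(S,S)-TsDPEN](p-cymene) in HCO2H/Et3N should then return the (S)-diol 5, with the sense known for acetophenone giving (S)-1-phenylethanol.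

Further compounds

F1 | step 13 | (S)-diaryl ether lacking the carboxyl group: 2-(benzyloxy)-1-{4-[1-(tert-butyldimethylsilyloxy)-3-methyl-3-(triethylsilyloxy)butyl]-3-methoxyphenoxy}-4-methyl-6-(triisopropylsilyloxymethyl)benzene | COc1cc(Oc2c(OCc3ccccc3)cc(C)cc2CO[Si](C(C)C)(C(C)C)C(C)C)ccc1[C@@H](O[Si](C)(C)C(C)(C)C)CC(C)(C)O[Si](CC)(CC)CC
F2 | step 13 | aryllithium from F1, lithium on ring A C1 | COc1c([Li])c(Oc2c(OCc3ccccc3)cc(C)cc2CO[Si](C(C)C)(C(C)C)C(C)C)ccc1[C@@H](O[Si](C)(C)C(C)(C)C)CC(C)(C)O[Si](CC)(CC)CC
F3 | step 13 | lithium salt of 27 | COc1c(C(=O)[O-])c(Oc2c(OCc3ccccc3)cc(C)cc2CO[Si](C(C)C)(C(C)C)C(C)C)ccc1[C@@H](O[Si](C)(C)C(C)(C)C)CC(C)(C)O[Si](CC)(CC)CC.[Li+]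
F4 | step 6 | (S)-4-[1-(tert-butyldimethylsilyloxy)-3-methyl-3-(triethylsilyloxy)butyl]-3-methoxyphenol | COc1cc(O)ccc1[C@@H](O[Si](C)(C)C(C)(C)C)CC(C)(C)O[Si](CC)(CC)CC
F5 | step 6 | (S)-4-[1-(tert-butyldimethylsilyloxy)-3-methyl-3-(triethylsilyloxy)butyl]-3-methoxyphenyl N,N-diethylcarbamate | COc1cc(OC(=O)N(CC)CC)ccc1[C@@H](O[Si](C)(C)C(C)(C)C)CC(C)(C)O[Si](CC)(CC)CC
F6 | step 6 | aryllithium from F5, lithium between carbamate and methoxy | COc1c([Li])c(OC(=O)N(CC)CC)ccc1[C@@H](O[Si](C)(C)C(C)(C)C)CC(C)(C)O[Si](CC)(CC)CC
F7 | step 6 | (S)-4-[1-(tert-butyldimethylsilyloxy)-3-methyl-3-(triethylsilyloxy)butyl]-3-methoxy-2-(trimethylsilyl)phenyl N,N-diethylcarbamate | COc1c([Si](C)(C)C)c(OC(=O)N(CC)CC)ccc1[C@@H](O[Si](C)(C)C(C)(C)C)CC(C)(C)O[Si](CC)(CC)CC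
F8 | step 2 | racemic 4-(1-hydroxy-3-methylbut-3-en-1-yl)-3-methoxyphenyl N-isopropylcarbamate | COc1cc(OC(=O)NC(C)C)ccc1C(O)CC(C)=C
F9 | step 2 | racemic 4-(1,3-dihydroxy-3-methylbutyl)-3-methoxyphenyl N-isopropylcarbamate | COc1cc(OC(=O)NC(C)C)ccc1C(O)CC(C)(C)O
F10 | step 2 | 4-(3-hydroxy-3-methylbutanoyl)-3-methoxyphenyl N-isopropylcarbamate | COc1cc(OC(=O)NC(C)C)ccc1C(=O)CC(C)(C)O
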